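Ring B of the labdane core is closed in one thermal operation across C9–C10 and C6–C7. The precursor is a ring A cyclohexene whose carbinol carbon C6 carries an (E)-4-methylpenta-2,4-dienyl chain bound through the future side-chain carbon C12. An oxy-Cope shift moves the chain from C6 to C10 (C9–C10 bond, quaternary C10) and unveils the C6 aldehyde, which closes onto the isopropenyl unit C7=C8 by a carbonyl-ene reaction (C6–C7 bond). The step exploits the C10=C5–C6(O) allylic carbinol of ring A and the 1,3 relation between the C6 oxygen and C8 in ring B. The C9 vinyl group then becomes C11–C12 of the side chain.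

Key step: step 10

Remark: locants are the labdane locants of the target (C1–C20); β is the face of the C10 methyl (C20), α the opposite face.
Remark: in step 8 the sense of induction is assumed to follow that known for aryl and α,β-unsaturated aldehydes ((R)-catalyst gives the (R)-carbinol), so (S)-TRIP is used.
Remark: (E)-3-iodobut-2-enoic acid 23 is taken as a purchasable compound.

Step 1
Reactants: 1 geranyl acetate
Product: 2 (2E,6E)-8-hydroxygeranyl acetate
Conditions: SeO2 (cat.), t-BuOOH, salicylic acid (cat.), CH2Cl2, rt
Reagents that add atoms: tert-butyl hydroperoxide CC(C)(C)OO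
Why: Selenium dioxide allylic oxidation (ene reaction then [2,3]-shift) should hydroxylate the (E)-methyl group of the electron-richer terminal alkene, the alkene next to the acetate being deactivated.

Step 2
Reactants: 2 (2E,6E)-8-hydroxygeranyl acetate
Product: 3 (6R,7R)-6,7-epoxy-8-hydroxygeranyl acetate
Conditions: Ti(OiPr)4 (cat.), D-(−)-diethyl tartrate (cat.), t-BuOOH, 4 Å MS, CH2Cl2, −20 °C
Reagents that add atoms: tert-butyl hydroperoxide CC(C)(C)OO
Why: Sharpless asymmetric epoxidation of the (E)-allylic alcohol with the D-tartrate should deliver oxygen to the face that gives the (2R,3R)-epoxy alcohol, which fixes the later C3 and, through the cyclisation, C4.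

Step 3
Reactants: 3 (6R,7R)-6,7-epoxy-8-hydroxygeranyl acetate
Product: 4 (6R,7R)-8-(tert-butyldiphenylsilyloxy)-6,7-epoxygeranyl acetate
Conditions: TBDPSCl, imidazole, DMF, rt
Reagents that add atoms: tert-butyl(chloro)diphenylsilane CC(C)(C)[Si](Cl)(c1ccccc1)c1ccccc1
Why: Silylation of the primary alcohol gives a bulky, robust ether for the later C19 oxygen and touches no stereocentre.

Step 4
Reactants: 4 (6R,7R)-8-(tert-butyldiphenylsilyloxy)-6,7-epoxygeranyl acetate
Product: 5 ring A alcohol [(1S,5R,6S)-6-(TBDPS-oxymethyl)-5-hydroxy-6-methyl-2-methylidenecyclohexyl]methyl acetate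
Conditions: Cp2TiCl2 (2.2 equiv), Mn dust, THF, rt (Cp2TiCl formed in the flask); dilute aq. HCl work-up
Reagents that add atoms: none
Why: Titanocene monochloride (trivalent titanium) should open the epoxide homolytically at its tertiary carbon and the β-titanoxy radical should close 6-endo onto the trisubstituted alkene (radical epoxy-polyene cyclisation) through a chair with the titanoxy, silyloxymethyl and acetoxymethyl groups equatorial, so that C3 keeps the epoxide configuration and the C4 methyl and the C5 acetoxymethyl both end up cis to the C3 oxygen; trapping by a second titanium centre and β-hydride elimination give the exocyclic alkene.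

Step 5
Reactants: 5 ring A alcohol; 6 3-methylbutanoyl chloride (isovaleryl chloride)
Product: 7 isovalerate of 5 (C3 ester; C6 acetate; C19 silyl ether)
Conditions: pyridine, DMAP (cat.), CH2Cl2, 0 °C to rt
Reagents that add atoms: none
Why: DMAP-catalysed acylation of the only free hydroxyl installs the isovalerate of the target early, with retention at C3.

Step 6
Reactants: 7 isovalerate
Product: 8 primary alcohol (C6–OH free; C3 isovalerate kept)
Conditions: K2CO3 (cat.), MeOH, 0 °C
Reagents that add atoms: none
Why: Base-catalysed transesterification should cleave the unhindered primary acetate much faster than the β-branched isovalerate on a secondary carbon next to the quaternary C4.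

Step 7
Reactants: 8 primary alcohol
Product: 10 ring A enal (1R,2S)-2-(TBDPS-oxymethyl)-3-formyl-2,4-dimethylcyclohex-3-en-1-yl 3-methylbutanoate, via β,γ-unsaturated aldehyde 9 (not isolated)
Conditions: TEMPO (cat.), PhI(OAc)2, CH2Cl2, rt; then DBU (cat.), rt
Reagents that add atoms: none
Why: Oxoammonium oxidation of the primary alcohol followed by base-mediated prototropic shift of the exocyclic alkene into conjugation should give the tetrasubstituted enal and removes the C5 stereocentre.

Step 8
Reactants: 10 ring A enal; 11 allylboronic acid pinacol ester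
Product: 12 (6S)-homoallylic alcohol (3-[(1S)-1-hydroxybut-3-enyl] analogue of 10)
Conditions: (S)-TRIP (5 mol %), 4 Å MS, toluene, −30 °C to rt; aqueous work-up
Reagents that add atoms: none
Why: Chiral phosphoric acid-catalysed allylboration proceeds through a closed chair six-membered transition state in which the catalyst holds the boronate and the formyl hydrogen, so that catalyst control should set the (S)-carbinol at C6.

Step 9
Reactants: 12 (6S)-homoallylic alcohol; 13 isoprene
Product: 14 (6S)-dienol (3-[(1S,3E)-1-hydroxy-5-methylhexa-3,5-dienyl] analogue of 10)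
Conditions: second-generation Hoveyda–Grubbs catalyst RuCl2(SIMes)(=CH-C6H4-2-OiPr) (5 mol %), isoprene in excess, CH2Cl2, 40 °C, sealed tube
Reagents that add atoms: none
Why: Ene–diene cross-metathesis should join the terminal vinyl of 12 to the monosubstituted alkene of isoprene (the 1,1-disubstituted and tetrasubstituted alkenes are inert) and give the thermodynamic (E)-diene with loss of ethylene.

Step 10
Reactants: 14 (6S)-dienol
Product: 17 bicyclic homoallylic alcohol (6β-OH; 8(17)-methylene; 9α-vinyl; 5α-H; 10β-methyl), via enol 15 (not isolated), via aldehyde 16 (not isolated)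
Conditions: toluene (0.01 M), DBU (0.2 equiv), 210 °C, sealed vessel (microwave)
Reagents that add atoms: none
Why: Heating triggers an oxy-Cope [3,3]-sigmatropic shift of the 1,5-dien-3-ol C10=C5–C6(OH)–C12–C11=C9, which forms C9–C10 and breaks C6–C12 to give enol 15; DBU-assisted tautomerisation gives aldehyde 16, which closes onto the isopropenyl group by an intramolecular type 2 carbonyl-ene reaction that forms C6–C7 and passes a C17 hydrogen to oxygen, the closest known reaction type being the thermal tandem oxy-Cope/carbonyl-ene cascade of 1,2-dialkenyl cycloalkanols. Ring B (six-membered) is closed by attack of the aldehyde carbon C6 on the terminal carbon C7 of the 1,1-disubstituted alkene (endo with respect to that alkene) in a chair-like six-centre transition state. C10 is set in the chair transition state of the [3,3] shift by chirality transfer from the (S)-carbinol C6, whose hydroxyl sits pseudo-equatorial, so that the chain crosses the α-face, away from the pseudo-axial C19 silyloxymethyl group, and the C20 methyl ends up β; the (E)-geometry of C11=C9 fixes C9 (vinyl α) in the same chair. C5 is set by the keto tautomer that closes through the trans-fused chair (5α-H), and C6 by the need of the concerted hydrogen transfer for an axial carbonyl oxygen (6β-OH); C6 and C9 are re-set in steps 12 to 14, so only C10 has to be right here. The step needs the sigmatropic shift to beat retro-ene loss of the chain and needs the aldehyde to choose the isopropenyl over the vinyl group: dilute neutral conditions, the irreversible enol-to-aldehyde tautomerisation and the fact that the only allylic hydrogen of the vinyl group sits on the tether carbon C9, out of reach of a six-centre ene transition state, should secure this.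

Step 11
Reactants: 17 bicyclic homoallylic alcohol
Product: 18 primary alkylboronate (C12–Bpin; 8(17)-methylene kept)
Conditions: [Ir(cod)Cl]2 (1.5 mol %), dppe (3 mol %), HBpin, CH2Cl2, rt; aqueous work-up
Reagents that add atoms: pinacolborane [H]B1OC(C)(C)C(C)(C)O1
Why: Iridium-catalysed hydroboration should take the monosubstituted vinyl group in preference to the 1,1-disubstituted exocyclic alkene and give the linear boronate, the hydroxyl being borylated only transiently.

Step 12
Reactants: 18 primary alkylboronate
Product: 19 β,γ-unsaturated 6-ketone (8(17)-methylene)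
Conditions: Dess–Martin periodinane, CH2Cl2, rt
Reagents that add atoms: none
Why: Dess–Martin oxidation converts the hindered axial alcohol into the ketone under neutral conditions that leave the boronate, the esters and the silyl ether alone.

Step 13
Reactants: 19 β,γ-unsaturated 6-ketone
Product: 20 dienol acetate (6-acetoxy-6,8-diene; C8 methyl)
Conditions: isopropenyl acetate (solvent), TsOH·H2O (cat.), reflux
Reagents that add atoms: isopropenyl acetate CC(=C)OC(C)=O
Why: Acid-catalysed enol acetylation under equilibrating conditions should give the thermodynamic homoannular dienol acetate, in which the exocyclic alkene has moved to the tetrasubstituted C8=C9 position (C9 becomes planar and loses its axial chain) while C5, α to the carbonyl, can settle as the trans-fused 5α-H epimer.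

Step 14
Reactants: 20 dienol acetate
Product: 22 6β-hydroxy-8-ene boronate, via deconjugated ketone 21 (not isolated)
Conditions: NaBH4, EtOH/THF, 0 °C to rt
Reagents that add atoms: none
Why: Borohydride cleaves the enol acetate, the dienolate is protonated kinetically at C7 and the resulting β,γ-unsaturated ketone is reduced before it can reconjugate (deconjugative reduction of a dienol acetate), hydride arriving from the α-face because the β-face is shielded by the axial C20 methyl and C19 silyloxymethyl groups, which should give the axial 6β-alcohol.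

Step 15
Reactants: 23 (E)-3-iodobut-2-enoic acid; 24 2-(trimethylsilyl)ethanol
Product: 25 2-(trimethylsilyl)ethyl (E)-3-iodobut-2-enoate
Conditions: DCC, DMAP (cat.), CH2Cl2, 0 °C to rt
Reagents that add atoms: none
Why: Steglich esterification masks the acid as a fluoride-labile ester without touching the alkene geometry.

Step 16
Reactants: 22 6β-hydroxy-8-ene boronate; 25 2-(trimethylsilyl)ethyl (E)-3-iodobut-2-enoate
Product: 26 protected target (C15 TMSE ester; C19 TBDPS ether)
Conditions: Pd(OAc)2 (5 mol %), SPhos (10 mol %), K3PO4, THF/H2O, 60 °C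
Reagents that add atoms: none
Why: B-alkyl Suzuki–Miyaura coupling of the primary boronate with the alkenyl iodide should form C12–C13 with retention of the (E)-geometry, the bulky biarylphosphine favouring reductive elimination over β-hydride loss.

Step 17
Reactants: 26 protected target
Product: 27 target (13E)-6β,19-dihydroxy-3α-(3-methylbutanoyloxy)labda-8,13-dien-15-oic acid
Conditions: TBAF, THF, 0 °C to rt; aq. NH4Cl work-up
Reagents that add atoms: none
Why: Fluoride removes the silyl ether and fragments the 2-(trimethylsilyl)ethyl ester in one operation, while the isovalerate should stay in place because the C3 oxygen and C19 are antiperiplanar on ring A and acyl migration has no pathway.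

Compound list
1 | geranyl acetate | CC(C)=CCC/C(C)=C/COC(C)=O | starting material
2 | (2E,6E)-8-hydroxygeranyl acetate | OC/C(C)=C/CC/C(C)=C/COC(C)=O | intermediate
3 | (6R,7R)-6,7-epoxy-8-hydroxygeranyl acetate | OC[C@@]1(C)O[C@@H]1CC/C(C)=C/COC(C)=O | intermediate
4 | (6R,7R)-8-(tert-butyldiphenylsilyloxy)-6,7-epoxygeranyl acetate | CC(C)(C)[Si](c1ccccc1)(c1ccccc1)OC[C@@]1(C)O[C@@H]1CC/C(C)=C/COC(C)=O | intermediate
5 | [(1S,5R,6S)-6-(TBDPS-oxymethyl)-5-hydroxy-6-methyl-2-methylidenecyclohexyl]methyl acetate (OH cis to the 6-methyl and to the acetoxymethyl group) | C=C1CC[C@@H](O)[C@](C)(CO[Si](c2ccccc2)(c2ccccc2)C(C)(C)C)[C@H]1COC(C)=O | intermediate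
6 | 3-methylbutanoyl chloride | CC(C)CC(Cl)=O | starting material
7 | 3-methylbutanoate of 5 | C=C1CC[C@@H](OC(=O)CC(C)C)[C@](C)(CO[Si](c2ccccc2)(c2ccccc2)C(C)(C)C)[C@H]1COC(C)=O | intermediate
8 | primary alcohol from 7 (acetate removed) | C=C1CC[C@@H](OC(=O)CC(C)C)[C@](C)(CO[Si](c2ccccc2)(c2ccccc2)C(C)(C)C)[C@H]1CO | intermediate
9 | β,γ-unsaturated aldehyde from 8 | C=C1CC[C@@H](OC(=O)CC(C)C)[C@](C)(CO[Si](c2ccccc2)(c2ccccc2)C(C)(C)C)[C@H]1C=O | intermediate
10 | (1R,2S)-2-(TBDPS-oxymethyl)-3-formyl-2,4-dimethylcyclohex-3-en-1-yl 3-methylbutanoate | CC1=C(C=O)[C@@](C)(CO[Si](c2ccccc2)(c2ccccc2)C(C)(C)C)[C@H](OC(=O)CC(C)C)CC1 | intermediate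
11 | allylboronic acid pinacol ester | C=CCB1OC(C)(C)C(C)(C)O1 | starting material
12 | 3-[(1S)-1-hydroxybut-3-enyl] analogue of 10 | CC1=C([C@@H](O)CC=C)[C@@](C)(CO[Si](c2ccccc2)(c2ccccc2)C(C)(C)C)[C@H](OC(=O)CC(C)C)CC1 | intermediate
13 | isoprene (2-methylbuta-1,3-diene) | C=CC(C)=C | starting material
14 | 3-[(1S,3E)-1-hydroxy-5-methylhexa-3,5-dienyl] analogue of 10 | CC1=C([C@@H](O)C/C=C/C(C)=C)[C@@](C)(CO[Si](c2ccccc2)(c2ccccc2)C(C)(C)C)[C@H](OC(=O)CC(C)C)CC1 | intermediate
15 | enol from the [3,3] shift (C5=C6 enol, OH cis to C4; C10 quaternary; C9 bearing vinyl and isopropenyl) | O/C=C1\[C@@](C)(CO[Si](c2ccccc2)(c2ccccc2)C(C)(C)C)[C@H](OC(=O)CC(C)C)CC[C@]1(C)[C@H](C=C)C(C)=C | intermediate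
16 | aldehyde tautomer of 15 (5α-H, formyl equatorial) | O=C[C@H]1[C@@](C)(CO[Si](c2ccccc2)(c2ccccc2)C(C)(C)C)[C@H](OC(=O)CC(C)C)CC[C@]1(C)[C@H](C=C)C(C)=C | intermediate
17 | 19-(TBDPS-oxy)-6β-hydroxy-9α-vinyl-8(17)-methylene trans-decalin 3α-isovalerate (13,14,15,16-tetranor-labda-8(17),11-diene, 9βH) | C=C1[C@@H](C=C)[C@@]2(C)CC[C@@H](OC(=O)CC(C)C)[C@](C)(CO[Si](c3ccccc3)(c3ccccc3)C(C)(C)C)[C@@H]2[C@H](O)C1 | intermediate
18 | C12 pinacol boronate of 17 (vinyl converted to CH2CH2Bpin) | C=C1[C@@H](CCB2OC(C)(C)C(C)(C)O2)[C@@]2(C)CC[C@@H](OC(=O)CC(C)C)[C@](C)(CO[Si](c3ccccc3)(c3ccccc3)C(C)(C)C)[C@@H]2[C@H](O)C1 | intermediate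
19 | 6-ketone of 18 | C=C1[C@@H](CCB2OC(C)(C)C(C)(C)O2)[C@@]2(C)CC[C@@H](OC(=O)CC(C)C)[C@](C)(CO[Si](c3ccccc3)(c3ccccc3)C(C)(C)C)[C@@H]2C(=O)C1 | intermediate
20 | 6-acetoxy-6,8-diene (dienol acetate) | CC1=C(CCB2OC(C)(C)C(C)(C)O2)[C@@]2(C)CC[C@@H](OC(=O)CC(C)C)[C@](C)(CO[Si](c3ccccc3)(c3ccccc3)C(C)(C)C)[C@@H]2C(OC(C)=O)=C1 | intermediate
21 | 6-oxo-8-ene (deconjugated ketone) | CC1=C(CCB2OC(C)(C)C(C)(C)O2)[C@@]2(C)CC[C@@H](OC(=O)CC(C)C)[C@](C)(CO[Si](c3ccccc3)(c3ccccc3)C(C)(C)C)[C@@H]2C(=O)C1 | intermediate
22 | 6β-hydroxy-8-ene boronate | CC1=C(CCB2OC(C)(C)C(C)(C)O2)[C@@]2(C)CC[C@@H](OC(=O)CC(C)C)[C@](C)(CO[Si](c3ccccc3)(c3ccccc3)C(C)(C)C)[C@@H]2[C@H](O)C1 | intermediate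
23 | (E)-3-iodobut-2-enoic acid | I/C(C)=C/C(=O)O | starting material
24 | 2-(trimethylsilyl)ethanol | C[Si](C)(C)CCO | starting material
25 | 2-(trimethylsilyl)ethyl (E)-3-iodobut-2-enoate | I/C(C)=C/C(=O)OCC[Si](C)(C)C | intermediate
26 | C15 2-(trimethylsilyl)ethyl ester, C19 TBDPS ether of the target | CC1=C(CC/C(C)=C/C(=O)OCC[Si](C)(C)C)[C@@]2(C)CC[C@@H](OC(=O)CC(C)C)[C@](C)(CO[Si](c3ccccc3)(c3ccccc3)C(C)(C)C)[C@@H]2[C@H](O)C1 | intermediate
27 | (13E)-6β,19-dihydroxy-3α-(3-methylbutanoyloxy)labda-8,13-dien-15-oic acid, (3R,4S,5R,6R,10S) | CC1=C(CC/C(C)=C/C(=O)O)[C@@]2(C)CC[C@@H](OC(=O)CC(C)C)[C@](C)(CO)[C@@H]2[C@H](O)C1 | target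

Total step count: 17. Longest linear sequence: 16 (steps 1 to 14, 16 and 17; step 15 is a side branch).

Steps most likely to fail

Step 10. The neutral [3,3] shift has to build a quaternary centre from a tetrasubstituted alkene. It may be outrun by retro-ene fragmentation of the carbinol back to enal 10 and 2-methylpenta-1,4-diene, and the thermal ene closure may be slow. The fallback sets out from 14: the hydroxyl is silylated (TMSCl, imidazole) to the trimethylsilyl ether F1, which has no O–H for a retro-ene path; a thermal siloxy-Cope shift (toluene, 200 °C) gives the trimethylsilyl enol ether F2; dilute aqueous HCl in THF releases aldehyde 16, now isolated; Me2AlCl in CH2Cl2 at −78 °C closes ring B by the Lewis acid-promoted type 2 carbonyl-ene reaction. The fallback comes back to the route at 17.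

Step 13. Enol acetylation may stop at the semicyclic dienol acetate that keeps the exocyclic methylene, in which case step 14 would return the 8(17)-alkene; reconjugation during step 14 would give the 7-en-6-ol instead. The fallback sets out from 18 and leaves the C6 alcohol untouched: a cobalt-hydride hydrogen-atom-transfer isomerisation (Co(salen)Cl [salen = N,N′-bis(3,5-di-tert-butylsalicylidene)-1,2-cyclohexanediamine dianion] (cat.), PhSiH3 (cat.), benzene, rt) moves the 1,1-disubstituted alkene one position into the ring by a radical, non-ionic path. It comes back to the route at 22 and makes no new compound (F0).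

Step 8. The aldehyde is a tetrasubstituted enal next to a quaternary carbon, so the catalysed allylboration may be sluggish, and the existing stereocentres may oppose the catalyst and erode the facial selectivity at C6. The fallback sets out from 10: Barbier allylation (allyl bromide, Zn, THF/aq. NH4Cl) gives 12 together with its (6R)-epimer F3; Dess–Martin oxidation of the mixture gives the allyl ketone F4; Corey–Bakshi–Shibata reduction ((R)-2-methyl-CBS-oxazaborolidine, BH3·SMe2, THF, −30 °C) differentiates the bulky cyclohexenyl group from the allyl group. The fallback comes back to the route at 12.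

Further compounds
F1 | step 10 | trimethylsilyl ether of dienol 14 | CC1=C([C@@H](O[Si](C)(C)C)C/C=C/C(C)=C)[C@@](C)(CO[Si](c2ccccc2)(c2ccccc2)C(C)(C)C)[C@H](OC(=O)CC(C)C)CC1
F2 | step 10 | trimethylsilyl enol ether of aldehyde 16 | C[Si](C)(C)O/C=C1\[C@@](C)(CO[Si](c2ccccc2)(c2ccccc2)C(C)(C)C)[C@H](OC(=O)CC(C)C)CC[C@]1(C)[C@H](C=C)C(C)=C
F0 | step 13 | none | none
F3 | step 8 | (6R)-epimer of homoallylic alcohol 12 | CC1=C([C@H](O)CC=C)[C@@](C)(CO[Si](c2ccccc2)(c2ccccc2)C(C)(C)C)[C@H](OC(=O)CC(C)C)CC1
F4 | step 8 | allyl ketone (3-but-3-enoyl analogue of 10) | CC1=C(C(=O)CC=C)[C@@](C)(CO[Si](c2ccccc2)(c2ccccc2)C(C)(C)C)[C@H](OC(=O)CC(C)C)CC1
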